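**Plan**
- Retrosynthesis: the last operations only unmask or acetylate phenols. The single skeletal cut opens ring A at C1–C6 and C2–C3, giving an aroyl propiolate (its alkyne carbons become C1 and C2) and a 1,1-dimethoxy-3-silyloxybutadiene (C3–C6). The ynone is then cut at the carbinol–alkyne bond and at the aryl–CHO bond, back to orcinol and methyl propiolate.
- Enabling feature: ring A carries the ester (C1) and the aroyl group (C2) on neighbouring carbons, with oxygen at C3 (OMe) and C5 (OH). This is the pattern left when an acetylenic keto ester and a ketene-acetal/silyl-enol-ether diene combine and lose methanol.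
- Forward order: ring B is bought as orcinol and carried as its bis-MOM ether. Formylation between the two ethers, propiolate addition and oxidation give the ynone. The diene is made in two steps from 1,1-dimethoxyethene. Ring A is then formed by cycloaddition and aromatisation with the crowded diaryl ketone already in place.
- Endgame: acid removes the MOM ethers, one of the two equivalent ring-B phenols is acetylated, and buffered fluoride frees the ring-A phenol.
- Stereochemistry: there is none to set. The only selectivity to control is the regiochemistry of the cycloaddition, which the ketone of the ynone governs.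

Key step: step 7

Remark: the target has no stereogenic element, so the request for a single enantiomer imposes no requirement on the route.

**Route**

Step 1
Reactants: 1 orcinol
Product: 2 1,3-bis(methoxymethoxy)-5-methylbenzene
Conditions: MOMCl (2.5 equiv), i-Pr2NEt (3 equiv), CH2Cl2, 0 °C → rt
Reagents that add atoms: chloromethyl methyl ether (MOMCl), COCCl
Why: O-alkylation of both phenols by the α-chloro ether (MOM protection) should give a bis-acetal that tolerates organolithium reagents and directs the metalation of step 2.

Step 2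
Reactants: 2 1,3-bis(methoxymethoxy)-5-methylbenzene
Product: 4 2,6-bis(methoxymethoxy)-4-methylbenzaldehyde, via aryllithium 3 (not isolated)
Conditions: n-BuLi (1.1 equiv), THF, 0 °C → rt; DMF, 0 °C; H2O work-up
Reagents that add atoms: N,N-dimethylformamide (DMF), CN(C)C=O
Why: Directed ortho-metalation should occur at the ring position flanked by both MOM ethers, the most acidic and doubly coordinated site, and the aryllithium is then formylated by DMF.

Step 3
Reactants: 5 methyl propiolate; 4 2,6-bis(methoxymethoxy)-4-methylbenzaldehyde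
Product: 7 methyl 4-[2,6-bis(methoxymethoxy)-4-methylphenyl]-4-hydroxybut-2-ynoate (racemic), via lithium acetylide 6 (not isolated)
Conditions: LiHMDS (1.2 equiv), THF, −78 °C; then 4, −78 °C; AcOH quench, −78 °C → rt
Reagents that add atoms: none
Why: 1,2-Addition of a lithium acetylide to an aldehyde should proceed at −78 °C, where lithiated methyl propiolate is stable; the carbinol centre forms as a racemate and is erased in step 4.

Step 4
Reactants: 7 methyl 4-[2,6-bis(methoxymethoxy)-4-methylphenyl]-4-hydroxybut-2-ynoate
Product: 8 methyl 4-[2,6-bis(methoxymethoxy)-4-methylphenyl]-4-oxobut-2-ynoate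
Conditions: Dess–Martin periodinane (1.3 equiv), CH2Cl2, 0 °C → rt
Reagents that add atoms: none
Why: Dess–Martin oxidation of the benzylic and propargylic secondary alcohol should give the ynone under neutral, anhydrous conditions that spare the MOM ethers and the electrophilic alkyne.

Step 5
Reactants: 9 1,1-dimethoxyethene; 10 acetyl chloride
Product: 11 4,4-dimethoxybut-3-en-2-one
Conditions: Et3N (1.2 equiv), Et2O, 0 °C → rt
Reagents that add atoms: none
Why: C-Acylation of the electron-rich ketene acetal by the acid chloride, with loss of HCl to the amine, should give the β-acyl ketene acetal, a known acylation of ketene acetals.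

Step 6
Reactants: 11 4,4-dimethoxybut-3-en-2-one
Product: 12 1,1-dimethoxy-3-(triisopropylsilyloxy)buta-1,3-diene
Conditions: TIPSOTf (1.1 equiv), Et3N (1.5 equiv), Et2O, 0 °C; salts removed with pentane, diene used without chromatography
Reagents that add atoms: triisopropylsilyl trifluoromethanesulfonate (TIPSOTf), CC(C)[Si](OS(=O)(=O)C(F)(F)F)(C(C)C)C(C)C
Why: Soft enolisation of the methyl ketone with silyl triflate and amine (only the methyl group has α-hydrogens) should give the 2-silyloxydiene, and triisopropylsilyl is chosen because the aryl silyl ether it becomes must survive the acidic MOM cleavage of step 8.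

Step 7
Reactants: 8 methyl 4-[2,6-bis(methoxymethoxy)-4-methylphenyl]-4-oxobut-2-ynoate; 12 1,1-dimethoxy-3-(triisopropylsilyloxy)buta-1,3-diene
Product: 14 methyl 2-[2,6-bis(methoxymethoxy)-4-methylbenzoyl]-3-methoxy-5-(triisopropylsilyloxy)benzoate, via cyclohexadiene adduct 13 (not isolated)
Conditions: 12 (1.5 equiv), toluene, 0 °C → rt, then 60 °C
Reagents that add atoms: none
Why: The electron-rich diene and the doubly activated alkyne should combine in a normal-electron-demand, strongly asynchronous [4+2] cycloaddition in which the C1–C6 bond (diene methylene to the ester-bearing alkyne carbon, β to the ketone) runs ahead of the C2–C3 bond (ketene-acetal carbon to the aroyl-bearing carbon), after which the 3,3-dimethoxycyclohexa-1,4-diene 13 ionises at its doubly allylic ketal, loses a proton from C6 and so expels methanol to give the arene. The closest known reaction type is the Diels–Alder reaction of 1,1-dialkoxy-3-silyloxybutadienes with acetylenic ketones and esters followed by loss of alcohol to resorcinol monoethers. Ring A, the only ring formed, closes by intermolecular [4+2] cycloaddition that makes the C1–C6 and C2–C3 bonds in one operation. No stereocentre arises, because C3 and C6 of 13 each carry two identical substituents and the product is a planar arene. The step needs regioselectivity, which rests on the ketone being a stronger acceptor than the ester, so that the larger LUMO coefficient sits on the ester-bearing carbon and meets the large HOMO coefficient at the diene methylene; the 2,6-disubstituted aryl ring is twisted out of the carbonyl plane, so it does not weaken the ketone by donation, and its bulk screens the carbonyl from 1,2-attack. Under these neutral conditions the silyl enol ether should end as the aryl silyl ether at C5 and the surviving methoxy group sits at C3.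

Step 8
Reactants: 14 methyl 2-[2,6-bis(methoxymethoxy)-4-methylbenzoyl]-3-methoxy-5-(triisopropylsilyloxy)benzoate
Product: 15 methyl 2-(2,6-dihydroxy-4-methylbenzoyl)-3-methoxy-5-(triisopropylsilyloxy)benzoate
Conditions: conc. aq. HCl (cat.), MeOH, 40 °C
Reagents that add atoms: none
Why: Acid-catalysed acetal exchange with methanol should remove both phenolic MOM ethers, helped by the neighbouring carbonyl, while the aryl triisopropylsilyl ether on the electron-poor ring and the methyl ester (in methanol) persist.

Step 9
Reactants: 15 methyl 2-(2,6-dihydroxy-4-methylbenzoyl)-3-methoxy-5-(triisopropylsilyloxy)benzoate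
Product: 16 methyl 2-(2-acetoxy-6-hydroxy-4-methylbenzoyl)-3-methoxy-5-(triisopropylsilyloxy)benzoate
Conditions: Ac2O (1.0 equiv), pyridine, CH2Cl2, 0 °C
Reagents that add atoms: acetic anhydride, CC(=O)OC(C)=O
Why: Phenol acetylation with one equivalent of anhydride should stop at the monoacetate, because the two ring-B hydroxyls are equivalent (only one monoacetate exists) and the hydroxyl that remains is held in a hydrogen bond to the ketone and is acylated more slowly.

Step 10
Reactants: 16 methyl 2-(2-acetoxy-6-hydroxy-4-methylbenzoyl)-3-methoxy-5-(triisopropylsilyloxy)benzoate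
Product: 17 penibenzophenone C, methyl 2-(2-acetoxy-6-hydroxy-4-methylbenzoyl)-5-hydroxy-3-methoxybenzoate
Conditions: TBAF (1.1 equiv), AcOH (1.1 equiv), THF, 0 °C
Reagents that add atoms: none
Why: Fluoride-induced cleavage of an aryl silyl ether (the phenoxide para to the ketone is a good leaving group) should be fast at 0 °C, and the acetic acid buffer protonates the phenoxide at once so that the aryl acetate is neither cleaved nor transferred.

**Compound list**
1 | orcinol (5-methylbenzene-1,3-diol) | Cc1cc(O)cc(O)c1 | starting material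
2 | 1,3-bis(methoxymethoxy)-5-methylbenzene | COCOc1cc(C)cc(OCOC)c1 | intermediate
3 | [2,6-bis(methoxymethoxy)-4-methylphenyl]lithium | [Li]c1c(OCOC)cc(C)cc1OCOC | intermediate (not isolated)
4 | 2,6-bis(methoxymethoxy)-4-methylbenzaldehyde | O=Cc1c(OCOC)cc(C)cc1OCOC | intermediate
5 | methyl propiolate | C#CC(=O)OC | starting material
6 | methyl 3-lithioprop-2-ynoate | [Li]C#CC(=O)OC | intermediate (not isolated)
7 | methyl 4-[2,6-bis(methoxymethoxy)-4-methylphenyl]-4-hydroxybut-2-ynoate (racemic) | COC(=O)C#CC(O)c1c(OCOC)cc(C)cc1OCOC | intermediate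
8 | methyl 4-[2,6-bis(methoxymethoxy)-4-methylphenyl]-4-oxobut-2-ynoate | COC(=O)C#CC(=O)c1c(OCOC)cc(C)cc1OCOC | intermediate
9 | 1,1-dimethoxyethene | C=C(OC)OC | starting material
10 | acetyl chloride | CC(Cl)=O | starting material
11 | 4,4-dimethoxybut-3-en-2-one | CC(=O)C=C(OC)OC | intermediate
12 | 1,1-dimethoxy-3-(triisopropylsilyloxy)buta-1,3-diene | COC(OC)=CC(=C)O[Si](C(C)C)(C(C)C)C(C)C | intermediate
13 | methyl 2-[2,6-bis(methoxymethoxy)-4-methylbenzoyl]-3,3-dimethoxy-5-(triisopropylsilyloxy)cyclohexa-1,4-diene-1-carboxylate | COC(=O)C1=C(C(=O)c2c(OCOC)cc(C)cc2OCOC)C(OC)(OC)C=C(O[Si](C(C)C)(C(C)C)C(C)C)C1 | intermediate (not isolated)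
14 | methyl 2-[2,6-bis(methoxymethoxy)-4-methylbenzoyl]-3-methoxy-5-(triisopropylsilyloxy)benzoate | COC(=O)c1cc(O[Si](C(C)C)(C(C)C)C(C)C)cc(OC)c1C(=O)c1c(OCOC)cc(C)cc1OCOC | intermediate
15 | methyl 2-(2,6-dihydroxy-4-methylbenzoyl)-3-methoxy-5-(triisopropylsilyloxy)benzoate | COC(=O)c1cc(O[Si](C(C)C)(C(C)C)C(C)C)cc(OC)c1C(=O)c1c(O)cc(C)cc1O | intermediate
16 | methyl 2-(2-acetoxy-6-hydroxy-4-methylbenzoyl)-3-methoxy-5-(triisopropylsilyloxy)benzoate | COC(=O)c1cc(O[Si](C(C)C)(C(C)C)C(C)C)cc(OC)c1C(=O)c1c(O)cc(C)cc1OC(C)=O | intermediate
17 | penibenzophenone C, methyl 2-(2-acetoxy-6-hydroxy-4-methylbenzoyl)-5-hydroxy-3-methoxybenzoate | COC(=O)c1cc(O)cc(OC)c1C(=O)c1c(O)cc(C)cc1OC(C)=O | target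

**Step count**
Total: 10 steps. Longest linear sequence: 8 steps (steps 1, 2, 3, 4, 7, 8, 9, 10, from orcinol); the diene branch is 2 steps.

**Steps most likely to fail**

Step 7. The risk is erosion of regiocontrol: if the twisted aroyl ketone polarises the alkyne little more than the ester does, part of the diene methylene would bond to the aroyl-bearing carbon and the methoxy group would end next to the ester. The fallback removes the competing acceptor; it sets out from aldehyde 4 and rejoins the route at 14. 3,3-Diethoxyprop-1-yne is deprotonated with n-BuLi in THF at −78 °C to (3,3-diethoxyprop-1-yn-1-yl)lithium F1, which should add to 4 to give 1-[2,6-bis(methoxymethoxy)-4-methylphenyl]-4,4-diethoxybut-2-yn-1-ol F2. Dess–Martin oxidation should give 1-[2,6-bis(methoxymethoxy)-4-methylphenyl]-4,4-diethoxybut-2-yn-1-one F3, in which the ketone is the only acceptor. Cycloaddition with diene 12 in warm toluene should pass through the adduct [2,6-bis(methoxymethoxy)-4-methylphenyl][2-(diethoxymethyl)-6,6-dimethoxy-4-(triisopropylsilyloxy)cyclohexa-1,4-dien-1-yl]methanone F4, which loses methanol to the arene [2,6-bis(methoxymethoxy)-4-methylphenyl][2-(diethoxymethyl)-6-methoxy-4-(triisopropylsilyloxy)phenyl]methanone F5. PPTS in wet acetone should hydrolyse the aryl aldehyde acetal, leaving the phenolic MOM ethers, to give 2-[2,6-bis(methoxymethoxy)-4-methylbenzoyl]-3-methoxy-5-(triisopropylsilyloxy)benzaldehyde F6. Pinnick oxidation (NaClO2, NaH2PO4, 2-methylbut-2-ene) should give 2-[2,6-bis(methoxymethoxy)-4-methylbenzoyl]-3-methoxy-5-(triisopropylsilyloxy)benzoic acid F7, and trimethylsilyldiazomethane in toluene/methanol should convert it into ester 14.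

Step 9. The risk is poor discrimination between the first and second acylation, so that diol, monoacetate and diacetate form together. The fallback differentiates the two ring-B oxygens before acylation; it sets out from 14 and rejoins the route at 16. Brief treatment of 14 with dilute HCl in methanol at 0 °C should cleave only one MOM ether, since the first cleavage is assisted by the neighbouring carbonyl and the phenol it frees then ties up that carbonyl in a hydrogen bond. The product is methyl 2-[2-hydroxy-6-(methoxymethoxy)-4-methylbenzoyl]-3-methoxy-5-(triisopropylsilyloxy)benzoate F8. Exhaustive acetylation (excess Ac2O, pyridine, DMAP) should give methyl 2-[2-acetoxy-6-(methoxymethoxy)-4-methylbenzoyl]-3-methoxy-5-(triisopropylsilyloxy)benzoate F9. The remaining MOM ether is then removed with trifluoroacetic acid in CH2Cl2 containing a little water at 0 °C, a non-alcoholic acid that should leave the aryl acetate and the silyl ether intact and deliver 16.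

Step 10. The risk is cleavage or transfer of the aryl acetate when fluoride generates a phenoxide in its presence. The fallback exchanges the silyl ether for a benzyl ether before the acetate is introduced, so that the last step is a neutral hydrogenolysis; it sets out from 14 and rejoins the route at the target 17. TBAF in THF should convert 14 into methyl 2-[2,6-bis(methoxymethoxy)-4-methylbenzoyl]-5-hydroxy-3-methoxybenzoate F10. Benzyl bromide and K2CO3 in DMF should give methyl 5-(benzyloxy)-2-[2,6-bis(methoxymethoxy)-4-methylbenzoyl]-3-methoxybenzoate F11. HCl in methanol should remove both MOM ethers to give methyl 5-(benzyloxy)-2-(2,6-dihydroxy-4-methylbenzoyl)-3-methoxybenzoate F12. One equivalent of Ac2O in pyridine should give methyl 2-(2-acetoxy-6-hydroxy-4-methylbenzoyl)-5-(benzyloxy)-3-methoxybenzoate F13. Hydrogenolysis (H2, Pd/C, EtOAc, rt) should then release 17 without touching the acetate or the hindered, hydrogen-bonded ketone.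

**Further compounds**
F1 | step 7 | (3,3-diethoxyprop-1-yn-1-yl)lithium | [Li]C#CC(OCC)OCC
F2 | step 7 | 1-[2,6-bis(methoxymethoxy)-4-methylphenyl]-4,4-diethoxybut-2-yn-1-ol (racemic) | CCOC(OCC)C#CC(O)c1c(OCOC)cc(C)cc1OCOC
F3 | step 7 | 1-[2,6-bis(methoxymethoxy)-4-methylphenyl]-4,4-diethoxybut-2-yn-1-one | CCOC(OCC)C#CC(=O)c1c(OCOC)cc(C)cc1OCOC
F4 | step 7 | [2,6-bis(methoxymethoxy)-4-methylphenyl][2-(diethoxymethyl)-6,6-dimethoxy-4-(triisopropylsilyloxy)cyclohexa-1,4-dien-1-yl]methanone | CCOC(OCC)C1=C(C(=O)c2c(OCOC)cc(C)cc2OCOC)C(OC)(OC)C=C(O[Si](C(C)C)(C(C)C)C(C)C)C1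
F5 | step 7 | [2,6-bis(methoxymethoxy)-4-methylphenyl][2-(diethoxymethyl)-6-methoxy-4-(triisopropylsilyloxy)phenyl]methanone | CCOC(OCC)c1cc(O[Si](C(C)C)(C(C)C)C(C)C)cc(OC)c1C(=O)c1c(OCOC)cc(C)cc1OCOC
F6 | step 7 | 2-[2,6-bis(methoxymethoxy)-4-methylbenzoyl]-3-methoxy-5-(triisopropylsilyloxy)benzaldehyde | O=Cc1cc(O[Si](C(C)C)(C(C)C)C(C)C)cc(OC)c1C(=O)c1c(OCOC)cc(C)cc1OCOC
F7 | step 7 | 2-[2,6-bis(methoxymethoxy)-4-methylbenzoyl]-3-methoxy-5-(triisopropylsilyloxy)benzoic acid | OC(=O)c1cc(O[Si](C(C)C)(C(C)C)C(C)C)cc(OC)c1C(=O)c1c(OCOC)cc(C)cc1OCOC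
F8 | step 9 | methyl 2-[2-hydroxy-6-(methoxymethoxy)-4-methylbenzoyl]-3-methoxy-5-(triisopropylsilyloxy)benzoate | COC(=O)c1cc(O[Si](C(C)C)(C(C)C)C(C)C)cc(OC)c1C(=O)c1c(O)cc(C)cc1OCOC
F9 | step 9 | methyl 2-[2-acetoxy-6-(methoxymethoxy)-4-methylbenzoyl]-3-methoxy-5-(triisopropylsilyloxy)benzoate | COC(=O)c1cc(O[Si](C(C)C)(C(C)C)C(C)C)cc(OC)c1C(=O)c1c(OC(C)=O)cc(C)cc1OCOC
F10 | step 10 | methyl 2-[2,6-bis(methoxymethoxy)-4-methylbenzoyl]-5-hydroxy-3-methoxybenzoate | COC(=O)c1cc(O)cc(OC)c1C(=O)c1c(OCOC)cc(C)cc1OCOC
F11 | step 10 | methyl 5-(benzyloxy)-2-[2,6-bis(methoxymethoxy)-4-methylbenzoyl]-3-methoxybenzoate | COC(=O)c1cc(OCc2ccccc2)cc(OC)c1C(=O)c1c(OCOC)cc(C)cc1OCOC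
F12 | step 10 | methyl 5-(benzyloxy)-2-(2,6-dihydroxy-4-methylbenzoyl)-3-methoxybenzoate | COC(=O)c1cc(OCc2ccccc2)cc(OC)c1C(=O)c1c(O)cc(C)cc1O
F13 | step 10 | methyl 2-(2-acetoxy-6-hydroxy-4-methylbenzoyl)-5-(benzyloxy)-3-methoxybenzoate | COC(=O)c1cc(OCc2ccccc2)cc(OC)c1C(=O)c1c(O)cc(C)cc1OC(C)=O
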